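**Retrosynthetic overview**

1. The strategy rests on the α-ketol hidden in the 3(2H)-furanone ring (O, C3, C2, C1, C10): quaternary C10 carries the C14 methyl and an oxygen and is bonded directly to the C1 carbonyl. C1–C10 is therefore cut as a crossed benzoin between a C1 aldehyde and a C10 methyl ketone, which closes the ten-membered carbocycle.
2. Ring order: ten-membered carbocycle (step 19); then, after the C3 dithiane is removed, the furanone (C10–O–C3) and the cis-fused 6,12-γ-lactone (both in step 21); last the C8 methacrylate and the free C9 hydroxyl.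
3. The open-chain precursor is joined at C6–C7 by an indium Barbier reaction of fragment A (C1–C6 Z-enal with C3 dithiane, from but-2-yn-1-ol, methyl propiolate and propane-1,3-dithiol) with fragment B (C7–C13 2-(bromomethyl)enoate carrying C8–C10, from diethyl L-tartrate and methyl propiolate).
4. Stereocentres: C8 and C9 from L-tartrate; C6 and C7 in the Barbier step (Z-allyl geometry, allylic 1,3-strain); C10 in the benzoin step (1,2-induction from C9).

Key step: step 19

Remark on the chemistry: germacrane numbering is used (ring C1–C10, lactone carbons C11–C13, C14 on C10, C15 on C4). The target SMILES is read as 4Z, 6S,7S,8S,9R,10R with a cis-fused 6,12-lactone, and the route is built for exactly this isomer.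

**Fragment A (C1–C6)**

Step 1
Reactants: 1 but-2-yn-1-ol
Product: 3 (2Z)-3-iodobut-2-en-1-ol, via sodium alkenylaluminate 2 (not isolated)
Conditions: NaAlH2(OCH2CH2OMe)2, THF, 0 °C → rt; then I2, −78 → 0 °C
Reagents that add atoms: iodine, II
Why: Hydroxyl-directed trans-hydroalumination puts aluminium on C3 in a five-membered oxaaluminacycle and iodinolysis with retention should give the Z-iodide, which fixes C6 and C3 cis across the future C4=C5 bond.

Step 2
Reactants: 3 (2Z)-3-iodobut-2-en-1-ol
Product: 4 (2Z)-3-iodobut-2-en-1-yl 2,2-dimethylpropanoate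
Conditions: PivCl, pyridine, DMAP (cat.), CH2Cl2, 0 °C
Reagents that add atoms: pivaloyl chloride, CC(C)(C)C(=O)Cl
Why: Simple acylation; the pivalate keeps the cis-disposed C6 hydroxyl from adding to the ynoate (furan formation) in steps 3 and 4.

Step 3
Reactants: 4 (2Z)-3-iodobut-2-en-1-yl 2,2-dimethylpropanoate; 5 methyl propiolate
Product: 6 methyl (4Z)-6-[(2,2-dimethylpropanoyl)oxy]-4-methylhex-4-en-2-ynoate
Conditions: PdCl2(PPh3)2 (cat.), CuI (cat.), K2CO3, THF, rt
Reagents that add atoms: none
Why: Sonogashira coupling of an alkenyl iodide proceeds with retention of alkene geometry, and the inorganic base avoids amine addition to the propiolate.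

Step 4
Reactants: 6 methyl (4Z)-6-[(2,2-dimethylpropanoyl)oxy]-4-methylhex-4-en-2-ynoate
Product: 8 methyl {2-[(2Z)-4-[(2,2-dimethylpropanoyl)oxy]but-2-en-2-yl]-1,3-dithian-2-yl}acetate, via vinyl sulfide thiol 7 (not isolated)
Conditions: HS(CH2)3SH, NaOMe (1.2 equiv), MeOH/CH2Cl2, −10 °C → rt
Reagents that add atoms: propane-1,3-dithiol, SCCCS
Why: Double conjugate (thia-Michael) addition to the ynoate: the first thiolate adds at C3, the second closes 6-exo on the same carbon, so C3 becomes the dithiane without the C4=C5 alkene taking part (any pivalate lost here converges in step 5).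

Step 5
Reactants: 8 methyl {2-[(2Z)-4-[(2,2-dimethylpropanoyl)oxy]but-2-en-2-yl]-1,3-dithian-2-yl}acetate
Product: 9 (2Z)-3-[2-(2-hydroxyethyl)-1,3-dithian-2-yl]but-2-en-1-ol
Conditions: i-Bu2AlH (5 equiv), CH2Cl2, −78 → 0 °C
Reagents that add atoms: none
Why: Hydride reduction takes the C1 methyl ester to the primary alcohol and cleaves the pivalate in the same operation.

Step 6
Reactants: 9 (2Z)-3-[2-(2-hydroxyethyl)-1,3-dithian-2-yl]but-2-en-1-ol
Product: 10 (2Z)-3-[2-(2-hydroxyethyl)-1,3-dithian-2-yl]but-2-enal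
Conditions: MnO2, CH2Cl2, rt
Reagents that add atoms: none
Why: MnO2 oxidises the allylic C6 alcohol selectively over the saturated C1 alcohol, and a β,β-disubstituted Z-enal of this type should keep its geometry under neutral conditions.

**Fragment B (C7–C13)**

Step 7
Reactants: 11 diethyl L-tartrate
Product: 13 diethyl (2R,3R)-2-hydroxy-3-[(4-methoxybenzyl)oxy]butanedioate, via dibutylstannylene acetal 12 (not isolated)
Conditions: Bu2SnO, PhMe, reflux (−H2O); then PMBCl, CsF, DMF, rt
Reagents that add atoms: 4-methoxybenzyl chloride, COc1ccc(CCl)cc1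
Why: Stannylene-mediated mono-alkylation; the C2 symmetry of tartrate makes both hydroxyls equivalent, so one mono-ether results (ether carbon = C9, free carbinol = C8).

Step 8
Reactants: 13 diethyl (2R,3R)-2-hydroxy-3-[(4-methoxybenzyl)oxy]butanedioate
Product: 14 ethyl (2R,3S)-3,4-dihydroxy-2-[(4-methoxybenzyl)oxy]butanoate
Conditions: BH3·SMe2, NaBH4 (5 mol%), THF, 0 °C → rt; MeOH quench
Reagents that add atoms: none
Why: Hydroxyl-directed borane reduction takes only the ester next to the free hydroxyl (C7) to the alcohol through a cyclic alkoxyborane; the diol is silylated without delay to avoid γ-lactonisation.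

Step 9
Reactants: 14 ethyl (2R,3S)-3,4-dihydroxy-2-[(4-methoxybenzyl)oxy]butanoate
Product: 15 ethyl (2R,3S)-3-hydroxy-2-[(4-methoxybenzyl)oxy]-4-[(triethylsilyl)oxy]butanoate
Conditions: TESCl (1.05 equiv), imidazole, CH2Cl2, −40 °C
Reagents that add atoms: chlorotriethylsilane, CC[Si](CC)(CC)Cl
Why: Silylation at low temperature is selective for the primary C7 hydroxyl over the flanked secondary C8 hydroxyl.

Step 10
Reactants: 15 ethyl (2R,3S)-3-hydroxy-2-[(4-methoxybenzyl)oxy]-4-[(triethylsilyl)oxy]butanoate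
Product: 16 ethyl (2R,3S)-3-[(tert-butyldimethylsilyl)oxy]-2-[(4-methoxybenzyl)oxy]-4-[(triethylsilyl)oxy]butanoate
Conditions: TBSOTf, 2,6-lutidine, CH2Cl2, −78 → 0 °C
Reagents that add atoms: tert-butyldimethylsilyl trifluoromethanesulfonate, CC(C)(C)[Si](C)(C)OS(=O)(=O)C(F)(F)F
Why: Silyl triflate protection of the hindered secondary C8 hydroxyl gives an ether that outlasts the later acid step, so only C6–OH can lactonise.

Step 11
Reactants: 16 ethyl (2R,3S)-3-[(tert-butyldimethylsilyl)oxy]-2-[(4-methoxybenzyl)oxy]-4-[(triethylsilyl)oxy]butanoate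
Product: 17 (2R,3S)-3-[(tert-butyldimethylsilyl)oxy]-N-methoxy-2-[(4-methoxybenzyl)oxy]-N-methyl-4-[(triethylsilyl)oxy]butanamide
Conditions: MeNH(OMe)·HCl, i-PrMgCl, THF, −20 → 0 °C
Reagents that add atoms: N,O-dimethylhydroxylamine hydrochloride, CNOC.Cl
Why: Aminolysis of the ester by the magnesium amide gives the Weinreb amide, which carries C10 as a latent methyl ketone through the coupling steps.

Step 12
Reactants: 17 (2R,3S)-3-[(tert-butyldimethylsilyl)oxy]-N-methoxy-2-[(4-methoxybenzyl)oxy]-N-methyl-4-[(triethylsilyl)oxy]butanamide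
Product: 18 (2R,3R)-3-[(tert-butyldimethylsilyl)oxy]-N-methoxy-2-[(4-methoxybenzyl)oxy]-N-methyl-4-oxobutanamide
Conditions: (COCl)2, DMSO, CH2Cl2, −78 → −30 °C; i-Pr2NEt, −78 → 0 °C
Reagents that add atoms: none
Why: Swern conditions convert a primary triethylsilyl ether directly into the aldehyde while the secondary TBS ether is inert, so a free γ-hydroxy Weinreb amide, which would lactonise, is never formed.

Step 13
Reactants: 5 methyl propiolate; 18 (2R,3R)-3-[(tert-butyldimethylsilyl)oxy]-N-methoxy-2-[(4-methoxybenzyl)oxy]-N-methyl-4-oxobutanamide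
Product: 20 methyl (4S,5R)-4-[(tert-butyldimethylsilyl)oxy]-3-hydroxy-6-[methoxy(methyl)amino]-5-[(4-methoxybenzyl)oxy]-2-methylidene-6-oxohexanoate (both C3 epimers), via vinylalane 19 (not isolated)
Conditions: i-Bu2AlH, N-methylmorpholine N-oxide, THF, 0 °C (with 5, slight excess); then 18, 0 °C → rt
Reagents that add atoms: none
Why: Vinylalumination: conjugate hydroalumination of the propiolate gives the α-alanyl acrylate, which adds to the aldehyde and delivers the Morita–Baylis–Hillman-type adduct without amine base, sparing the epimerisable, β-alkoxy aldehyde; the new carbinol centre is erased in step 14.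

Step 14
Reactants: 20 methyl (4S,5R)-4-[(tert-butyldimethylsilyl)oxy]-3-hydroxy-6-[methoxy(methyl)amino]-5-[(4-methoxybenzyl)oxy]-2-methylidene-6-oxohexanoate
Product: 21 methyl (2Z,4S,5R)-2-(bromomethyl)-4-[(tert-butyldimethylsilyl)oxy]-6-[methoxy(methyl)amino]-5-[(4-methoxybenzyl)oxy]-6-oxohex-2-enoate
Conditions: NBS, Me2S, CH2Cl2, 0 °C → rt
Reagents that add atoms: N-bromosuccinimide, O=C1CCC(=O)N1Br
Why: Corey–Kim-type activation of the allylic alcohol and SN2′ attack of bromide at the methylidene carbon should give the thermodynamically preferred Z-2-(bromomethyl)enoate (C8 chain cis to CH2Br).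

**Union and precursor**

Step 15
Reactants: 10 (2Z)-3-[2-(2-hydroxyethyl)-1,3-dithian-2-yl]but-2-enal; 21 methyl (2Z,4S,5R)-2-(bromomethyl)-4-[(tert-butyldimethylsilyl)oxy]-6-[methoxy(methyl)amino]-5-[(4-methoxybenzyl)oxy]-6-oxohex-2-enoate
Product: 23 open-chain (6S,7S,8S,9R) diol: C1 primary alcohol, C3 1,3-dithiane, 4Z alkene, free C6 hydroxyl, C7 bearing C11(=CH2)CO2Me, C8-OTBS, C9-OPMB, C10 Weinreb amide, via allylindium dibromide 22 (not isolated)
Conditions: In powder, THF/H2O (1:1), rt
Reagents that add atoms: none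
Why: Indium Barbier allylation through a chair transition state in which the allylindium reacts at its γ-carbon (C7): the Z geometry puts the C8 chain axial and gives the 6,7-syn adduct needed for the cis-lactone, and with H-8 eclipsing the alkene (allylic 1,3-strain) the aldehyde should approach C7 anti to the C9 branch, giving the 7,8-anti relationship.

Step 16
Reactants: 23 open-chain (6S,7S,8S,9R) diol
Product: 24 bis(triethylsilyl) ether of 23 (C1-OTES primary, C6-OTES secondary; otherwise unchanged)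
Conditions: TESOTf, 2,6-lutidine, CH2Cl2, −78 °C
Reagents that add atoms: triethylsilyl trifluoromethanesulfonate, CC[Si](CC)(CC)OS(=O)(=O)C(F)(F)F
Why: Silyl triflate protection of both hydroxyls blocks lactonisation of C6–OH onto the C12 ester and sets up the selective oxidation of step 18.

Step 17
Reactants: 24 bis(triethylsilyl) ether
Product: 25 C10 methyl ketone (6S,7S,8S,9R): as 24 with C10 = C(=O)CH3
Conditions: MeMgBr (2 equiv), THF, −40 → −20 °C
Reagents that add atoms: methylmagnesium bromide, C[Mg]Br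
Why: Weinreb ketone synthesis; the α-alkoxy amide, activated by chelation, should be consumed at a temperature where the hindered, α-branched acrylate methyl ester is inert.

Step 18
Reactants: 25 C10 methyl ketone
Product: 26 keto aldehyde (6S,7S,8S,9R): C1 aldehyde, C3 1,3-dithiane, 4Z alkene, C6-OTES, C7 bearing C11(=CH2)CO2Me, C8-OTBS, C9-OPMB, C10 methyl ketone
Conditions: (COCl)2, DMSO, CH2Cl2, −78 → −30 °C; Et3N, −78 → 0 °C
Reagents that add atoms: none
Why: Swern conditions oxidise the primary C1 triethylsilyl ether directly to the aldehyde while the secondary C6-OTES and C8-OTBS ethers survive, so the aldehyde is unmasked last.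

**Key step**

Step 19
Reactants: 26 keto aldehyde
Product: 27 ten-membered α-ketol (6S,7S,8S,9R,10R): C1 ketone, C10 tertiary alcohol bearing C14, C9-OPMB, C8-OTBS, C7 bearing C11(=CH2)CO2Me, C6-OTES, 4Z alkene, C3 spiro-1,3-dithiane
Conditions: 2-(pentafluorophenyl)-6,7-dihydro-5H-pyrrolo[2,1-c][1,2,4]triazol-2-ium tetrafluoroborate (20 mol%), DBU (15 mol%), CH2Cl2, 0.002 M (slow addition of 26), 25–40 °C
Reagents that add atoms: none
Why: Proposed new method: DBU frees the triazolylidene, which adds to the C1 aldehyde; proton transfer gives the catalyst-bound hydroxy-enamine, whose C1 attacks the C10 methyl ketone, and collapse of the adduct returns the carbene and leaves the C1 ketone beside the new C10 tertiary alcohol. The closest known reaction is the triazolium/DBU-catalysed intramolecular crossed aldehyde–ketone benzoin that gives five- and six-membered tertiary α-ketols; its use for a ten-membered ring is the unprecedented element. The carbocycle closes by 10-exo-trig addition of C1 to the C10 carbonyl, helped by the Z C4=C5 alkene and the quaternary C3 dithiane as turn elements, while high dilution suppresses the bimolecular aldehyde homo-benzoin. The new C10 centre is set by 1,2-induction from C9: in the dipole-minimised (polar Felkin–Anh/Cornforth) arrangement the nucleophile enters anti to the C9–OPMB bond, placing the C10 hydroxyl anti to the C9 oxygen along C8–C9–C10–C1 (10R), and an aminoindanol-derived chiral triazolium of matching sense can reinforce this. Cross-selectivity is built in, because the ketone cannot become an acyl-anion equivalent and is activated as an acceptor by its α-oxygen, the α-branched acrylate ester is a poor Stetter acceptor, and the dithiane keeps C3 from acting as a β-keto or β-leaving-group site. Holding DBU below the triazolium loading limits epimerisation at C9 and β-elimination of the C8 silyloxy group.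

**Endgame**

Step 20
Reactants: 27 ten-membered α-ketol
Product: 28 10-hydroxy-1,3-diketone (6S,7S,8S,9R,10R): as 27 with C3 = ketone (in equilibrium with its C3 hemiketal; used crude)
Conditions: Hg(ClO4)2, CaCO3, THF/H2O (5:1), 0 °C
Reagents that add atoms: water, O
Why: Thiophilic, buffered hydrolysis of a ketone-derived 1,3-dithiane is fast at 0 °C and should leave the alkenes, silyl ethers and PMB ether untouched.

Step 21
Reactants: 28 10-hydroxy-1,3-diketone
Product: 30 furanone lactone (6S,7S,8S,9R,10R): 3(2H)-furanone (O bridging C3 and C10), cis-fused 6,12-α-methylene-γ-lactone, C8-OTBS, C9-OPMB, via furanone hydroxy ester 29 (not isolated)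
Conditions: TsOH·H2O (cat.), wet CH2Cl2, rt
Reagents that add atoms: none
Why: Acid-catalysed cyclodehydration (C10–OH adds to the C3 carbonyl and water is lost to give the 3(2H)-furanone), TES cleavage and lactonisation of the freed C6 hydroxyl onto the C12 methyl ester; C8 stays silylated so only the 6,12-lactone can form, and its cis fusion follows from the 6,7-syn configuration.

Step 22
Reactants: 30 furanone lactone
Product: 31 C8 alcohol (6S,7R,8S,9R,10R; same geometry, descriptor at C7 changes by priority): as 30 with free C8 hydroxyl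
Conditions: HF·pyridine, pyridine, THF, 0 °C → rt
Reagents that add atoms: none
Why: Buffered fluoride desilylation removes the secondary TBS ether without the basic conditions that would endanger the α-methylene lactone or promote translactonisation.

Step 23
Reactants: 31 C8 alcohol
Product: 32 C8 methacrylate, C9 PMB ether (6S,7S,8S,9R,10R)
Conditions: methacrylic anhydride, Et3N, DMAP (cat.), CH2Cl2, 0 °C → rt
Reagents that add atoms: methacrylic anhydride, C=C(C)C(=O)OC(=O)C(C)=C
Why: DMAP-catalysed acylation of the only free hydroxyl; C9 is still blocked, so no regiochemical question arises.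

Step 24
Reactants: 32 C8 methacrylate, C9 PMB ether
Product: 33 target CNP0252578.4
Conditions: DDQ, CH2Cl2/pH 7 buffer (10:1), 0 °C → rt
Reagents that add atoms: none
Why: Oxidative PMB cleavage under neutral conditions frees the C9 hydroxyl last, with no neighbouring free hydroxyl to trap the oxocarbenium ion and no base to move the C8 acyl group.

**Compound list**

1 | but-2-yn-1-ol | CC#CCO | starting material
2 | sodium alkenylaluminate (five-membered oxaaluminacycle, not isolated) | [Na+].CC1=CCO[Al-]1(OCCOC)OCCOC | intermediate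
3 | (2Z)-3-iodobut-2-en-1-ol | C/C(I)=C/CO | intermediate
4 | (2Z)-3-iodobut-2-en-1-yl 2,2-dimethylpropanoate | C/C(I)=C/COC(=O)C(C)(C)C | intermediate
5 | methyl propiolate | C#CC(=O)OC | starting material
6 | methyl (4Z)-6-[(2,2-dimethylpropanoyl)oxy]-4-methylhex-4-en-2-ynoate | C/C(C#CC(=O)OC)=C/COC(=O)C(C)(C)C | intermediate
7 | methyl (4Z)-6-[(2,2-dimethylpropanoyl)oxy]-4-methyl-3-[(3-sulfanylpropyl)sulfanyl]hexa-2,4-dienoate (not isolated) | C/C(C(SCCCS)=CC(=O)OC)=C/COC(=O)C(C)(C)C | intermediate
8 | methyl {2-[(2Z)-4-[(2,2-dimethylpropanoyl)oxy]but-2-en-2-yl]-1,3-dithian-2-yl}acetate | C/C(C1(CC(=O)OC)SCCCS1)=C/COC(=O)C(C)(C)C | intermediate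
9 | (2Z)-3-[2-(2-hydroxyethyl)-1,3-dithian-2-yl]but-2-en-1-ol | C/C(C1(CCO)SCCCS1)=C/CO | intermediate
10 | (2Z)-3-[2-(2-hydroxyethyl)-1,3-dithian-2-yl]but-2-enal | C/C(C1(CCO)SCCCS1)=C/C=O | intermediate
11 | diethyl L-tartrate | CCOC(=O)[C@H](O)[C@@H](O)C(=O)OCC | starting material
12 | diethyl (4R,5R)-2,2-dibutyl-1,3,2-dioxastannolane-4,5-dicarboxylate (not isolated) | CCOC(=O)[C@@H]1O[Sn](CCCC)(CCCC)O[C@H]1C(=O)OCC | intermediate
13 | diethyl (2R,3R)-2-hydroxy-3-[(4-methoxybenzyl)oxy]butanedioate | CCOC(=O)[C@H](O)[C@@H](OCc1ccc(OC)cc1)C(=O)OCC | intermediate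
14 | ethyl (2R,3S)-3,4-dihydroxy-2-[(4-methoxybenzyl)oxy]butanoate | OC[C@H](O)[C@@H](OCc1ccc(OC)cc1)C(=O)OCC | intermediate
15 | ethyl (2R,3S)-3-hydroxy-2-[(4-methoxybenzyl)oxy]-4-[(triethylsilyl)oxy]butanoate | CC[Si](CC)(CC)OC[C@H](O)[C@@H](OCc1ccc(OC)cc1)C(=O)OCC | intermediate
16 | ethyl (2R,3S)-3-[(tert-butyldimethylsilyl)oxy]-2-[(4-methoxybenzyl)oxy]-4-[(triethylsilyl)oxy]butanoate | CC[Si](CC)(CC)OC[C@H](O[Si](C)(C)C(C)(C)C)[C@@H](OCc1ccc(OC)cc1)C(=O)OCC | intermediate
17 | (2R,3S)-3-[(tert-butyldimethylsilyl)oxy]-N-methoxy-2-[(4-methoxybenzyl)oxy]-N-methyl-4-[(triethylsilyl)oxy]butanamide | CC[Si](CC)(CC)OC[C@H](O[Si](C)(C)C(C)(C)C)[C@@H](OCc1ccc(OC)cc1)C(=O)N(C)OC | intermediate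
18 | (2R,3R)-3-[(tert-butyldimethylsilyl)oxy]-N-methoxy-2-[(4-methoxybenzyl)oxy]-N-methyl-4-oxobutanamide | O=C[C@H](O[Si](C)(C)C(C)(C)C)[C@@H](OCc1ccc(OC)cc1)C(=O)N(C)OC | intermediate
19 | methyl 2-(diisobutylalumanyl)prop-2-enoate (not isolated) | C=C(C(=O)OC)[Al](CC(C)C)CC(C)C | intermediate
20 | methyl (4S,5R)-4-[(tert-butyldimethylsilyl)oxy]-3-hydroxy-6-[methoxy(methyl)amino]-5-[(4-methoxybenzyl)oxy]-2-methylidene-6-oxohexanoate (C3 epimers) | C=C(C(=O)OC)C(O)[C@H](O[Si](C)(C)C(C)(C)C)[C@@H](OCc1ccc(OC)cc1)C(=O)N(C)OC | intermediate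
21 | methyl (2Z,4S,5R)-2-(bromomethyl)-4-[(tert-butyldimethylsilyl)oxy]-6-[methoxy(methyl)amino]-5-[(4-methoxybenzyl)oxy]-6-oxohex-2-enoate | BrC/C(C(=O)OC)=C\[C@H](O[Si](C)(C)C(C)(C)C)[C@@H](OCc1ccc(OC)cc1)C(=O)N(C)OC | intermediate
22 | allylindium dibromide from 21 (drawn as the dibromide, not isolated) | Br[In](Br)C/C(C(=O)OC)=C\[C@H](O[Si](C)(C)C(C)(C)C)[C@@H](OCc1ccc(OC)cc1)C(=O)N(C)OC | intermediate
23 | open-chain (6S,7S,8S,9R) diol (C1-OH, C6-OH, C3 dithiane, C8-OTBS, C9-OPMB, C10 Weinreb amide, C12 methyl ester) | CON(C)C(=O)[C@H](OCc1ccc(OC)cc1)[C@@H](O[Si](C)(C)C(C)(C)C)[C@@H](C(=C)C(=O)OC)[C@@H](O)/C=C(/C)C1(CCO)SCCCS1 | intermediate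
24 | bis(triethylsilyl) ether of 23 | CON(C)C(=O)[C@H](OCc1ccc(OC)cc1)[C@@H](O[Si](C)(C)C(C)(C)C)[C@@H](C(=C)C(=O)OC)[C@@H](O[Si](CC)(CC)CC)/C=C(/C)C1(CCO[Si](CC)(CC)CC)SCCCS1 | intermediate
25 | C10 methyl ketone (6S,7S,8S,9R) | CC(=O)[C@H](OCc1ccc(OC)cc1)[C@@H](O[Si](C)(C)C(C)(C)C)[C@@H](C(=C)C(=O)OC)[C@@H](O[Si](CC)(CC)CC)/C=C(/C)C1(CCO[Si](CC)(CC)CC)SCCCS1 | intermediate
26 | keto aldehyde, benzoin precursor (6S,7S,8S,9R) | CC(=O)[C@H](OCc1ccc(OC)cc1)[C@@H](O[Si](C)(C)C(C)(C)C)[C@@H](C(=C)C(=O)OC)[C@@H](O[Si](CC)(CC)CC)/C=C(/C)C1(CC=O)SCCCS1 | intermediate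
27 | ten-membered α-ketol with C3 dithiane (6S,7S,8S,9R,10R) | CC(C)(C)[Si](C)(C)O[C@H]1[C@@H](C(=C)C(=O)OC)[C@@H](O[Si](CC)(CC)CC)/C=C(/C)C2(SCCCS2)CC(=O)[C@](C)(O)[C@@H]1OCc1ccc(OC)cc1 | intermediate
28 | ten-membered 10-hydroxy-1,3-diketone (6S,7S,8S,9R,10R) | CC(C)(C)[Si](C)(C)O[C@H]1[C@@H](C(=C)C(=O)OC)[C@@H](O[Si](CC)(CC)CC)/C=C(/C)C(=O)CC(=O)[C@](C)(O)[C@@H]1OCc1ccc(OC)cc1 | intermediate
29 | furanone hydroxy ester (C6-OH, C12 methyl ester, not isolated) | CC(C)(C)[Si](C)(C)O[C@H]1[C@@H](C(=C)C(=O)OC)[C@@H](O)/C=C(/C)C2=CC(=O)[C@](C)(O2)[C@@H]1OCc1ccc(OC)cc1 | intermediate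
30 | furanone lactone, C8-OTBS, C9-OPMB (6S,7S,8S,9R,10R) | CC(C)(C)[Si](C)(C)O[C@H]1[C@H]2C(=C)C(=O)O[C@H]2/C=C(/C)C2=CC(=O)[C@](C)(O2)[C@@H]1OCc1ccc(OC)cc1 | intermediate
31 | furanone lactone, C8-OH, C9-OPMB | O[C@H]1[C@H]2C(=C)C(=O)O[C@H]2/C=C(/C)C2=CC(=O)[C@](C)(O2)[C@@H]1OCc1ccc(OC)cc1 | intermediate
32 | furanone lactone, C8 methacrylate, C9-OPMB | C=C(C)C(=O)O[C@H]1[C@H]2C(=C)C(=O)O[C@H]2/C=C(/C)C2=CC(=O)[C@](C)(O2)[C@@H]1OCc1ccc(OC)cc1 | intermediate
33 | CNP0252578.4 | C=C(C)C(=O)O[C@H]1[C@H]2C(=C)C(=O)O[C@H]2/C=C(/C)C2=CC(=O)[C@](C)(O2)[C@@H]1O | target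

**Step count and risks**

Total steps: 24. Longest linear sequence: 18 (steps 7–24, from diethyl L-tartrate).

Steps most likely to fail:

Step 19 (carbene-catalysed ring closure). The ring-closure equilibrium may lie on the open side (retro-benzoin of a strained tertiary ketol), bimolecular aldehyde dimerisation may win, or base may cause loss of the C8 silyloxy group or epimerisation at C9. Fallback, by known chemistry: from 26, reductive pinacol cyclisation with low-valent titanium (TiCl3(DME)1.5, Zn–Cu couple, DME, high dilution, rt; McMurry conditions stopped at the diol) would give the ten-membered 1,10-diol F1. Parikh–Doering oxidation (SO3·pyridine, DMSO, i-Pr2NEt) of its secondary C1 hydroxyl, the tertiary C10 hydroxyl being inert, comes back to the route at 27. C10 selectivity would then rest on substrate conformation, and the C10 epimers would have to be separated.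

Step 15 (indium Barbier union). Facial selectivity at C7 may be poor, the allylindium may react through its CH2 terminus because C7 is hindered, or its Z geometry may erode and lower the syn selectivity. Fallback: from 20, acetylation (Ac2O, DMAP) gives the allylic acetate F2; copper-catalysed SN2′ borylation (CuCl, B2pin2, KOAc, DMF) gives the allyl pinacolboronate F3 with the C8 chain cis to CH2B. Thermal allylboration of 10 (toluene, 60–80 °C) then proceeds through a tighter, boron-centred chair in which syn topology is tied strictly to alkene geometry and the allylic-strain bias of C8 is amplified; hydrolytic work-up comes back to the route at 23.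

Step 17 (Grignard addition to the Weinreb amide). The Grignard reagent may also attack the C12 methyl ester, by 1,2- or conjugate addition. Fallback: from 24, Cp2Zr(H)Cl (THF, rt) reduces the Weinreb amide to the C10 aldehyde F4 while the ester is not reduced. MeMgBr at −78 °C, where an aldehyde reacts far faster than an ester, gives the C10 carbinol F5 as an epimer mixture, and Parikh–Doering oxidation comes back to the route at 25.

**Further compounds**

F1 | step 19 | ten-membered 1,10-diol (C1 secondary alcohol, C10 tertiary alcohol; otherwise as 27) | CC(C)(C)[Si](C)(C)O[C@H]1[C@@H](C(=C)C(=O)OC)[C@@H](O[Si](CC)(CC)CC)/C=C(/C)C2(SCCCS2)CC(O)[C@](C)(O)[C@@H]1OCc1ccc(OC)cc1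
F2 | step 15 | acetate of 20 (C3 epimers) | C=C(C(=O)OC)C(OC(C)=O)[C@H](O[Si](C)(C)C(C)(C)C)[C@@H](OCc1ccc(OC)cc1)C(=O)N(C)OC
F3 | step 15 | allyl pinacolboronate, C8 chain cis to CH2B | CC1(C)OB(C/C(C(=O)OC)=C\[C@H](O[Si](C)(C)C(C)(C)C)[C@@H](OCc2ccc(OC)cc2)C(=O)N(C)OC)OC1(C)C
F4 | step 17 | C10 aldehyde (otherwise as 24) | O=C[C@H](OCc1ccc(OC)cc1)[C@@H](O[Si](C)(C)C(C)(C)C)[C@@H](C(=C)C(=O)OC)[C@@H](O[Si](CC)(CC)CC)/C=C(/C)C1(CCO[Si](CC)(CC)CC)SCCCS1
F5 | step 17 | C10 methyl carbinol, epimer mixture (otherwise as 24) | CC(O)[C@H](OCc1ccc(OC)cc1)[C@@H](O[Si](C)(C)C(C)(C)C)[C@@H](C(=C)C(=O)OC)[C@@H](O[Si](CC)(CC)CC)/C=C(/C)C1(CCO[Si](CC)(CC)CC)SCCCS1
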